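**Plan**
- Retrosynthetic cuts, in order: the O3–angeloyl ester; the C2–O bond (back to a C3 ketone); C11–C12 (sulfone alkylation by a bis-silylated allylic bromide carrying C12–C16); then C4–C5 and C9–C10 of the decalin.
- Enabling feature (labdane numbering: C17 methylene on C8, C18 CH2O and C19 methyl on C4, C20 methyl on C10): the 3-oxygenated trans-decalin C1–C10 with quaternary C4 and the C8=C17 exo-methylene is the chair–chair fold of an E,E-polyene whose C3–C4 epoxide carries C18 and whose last alkene is an allylsilane.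
- Forward: geranyl bromide and acetoacetate dianion, enol phosphate/silylmethyl coupling, terminal SeO2 oxidation and Sharpless epoxidation give the acyclic precursor; one Lewis-acid step closes ring A, then ring B.
- Then C11 becomes a sulfone and is joined to the C12–C16 bromide (from dihydroxyacetone via a butenolide). Desulfonylation, C3 ketone, C2 hydroxylation, reduction, angeloylation and global desilylation follow.
- Stereochemistry: C3 from the Sharpless epoxide (re-set later by axial hydride delivery); C4, C5, C9, C10 from epoxide configuration and alkene geometries in the cyclisation; C2 from face-selective enolate oxidation; 13Z from the butenolide ring; the angelate Z from angelic acid.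

Key step: step 9

Remark: labdane numbering is used for all bicyclic compounds (ent-labdane series; TBS = tert-butyldimethylsilyl, TBDPS = tert-butyldiphenylsilyl); 1,3-dihydroxyacetone is charged as its commercial dimer and drawn as the monomer.

Step 1
Reactants: 1 ethyl acetoacetate; 2 geranyl bromide [(2E)-1-bromo-3,7-dimethylocta-2,6-diene]
Product: 4 ethyl (6E)-7,11-dimethyl-3-oxododeca-6,10-dienoate, via acetoacetate dianion 3 (not isolated)
Conditions: NaH, THF, 0 °C; n-BuLi, 0 °C; then 2, 0 °C; 1 M HCl quench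
Reagents that add atoms: none
Why: The dianion of the β-keto ester is alkylated at its more basic terminal (γ) carbon by the primary allylic bromide in an SN2 reaction (acetoacetate dianion γ-alkylation), which leaves the E-alkene untouched.

Step 2
Reactants: 4 ethyl (6E)-7,11-dimethyl-3-oxododeca-6,10-dienoate
Product: 6 ethyl (2Z,6E)-3-[(diethoxyphosphoryl)oxy]-7,11-dimethyldodeca-2,6,10-trienoate, via sodium enolate 5 (not isolated)
Conditions: NaH, Et2O, 0 °C; ClP(O)(OEt)2, 0 °C → rt
Reagents that add atoms: diethyl chlorophosphate, CCOP(=O)(Cl)OCC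
Why: O-phosphorylation of the chelated sodium enolate should give the Z-enol phosphate (phosphate cis to the ester), the usual outcome for β-keto ester sodium enolates in ether.

Step 3
Reactants: 6 ethyl (2Z,6E)-3-[(diethoxyphosphoryl)oxy]-7,11-dimethyldodeca-2,6,10-trienoate
Product: 7 ethyl (2Z,6E)-7,11-dimethyl-3-[(trimethylsilyl)methyl]dodeca-2,6,10-trienoate
Conditions: Me3SiCH2MgCl, Ni(acac)2 (5 mol%), THF, 0 °C → rt
Reagents that add atoms: (trimethylsilyl)methylmagnesium chloride, C[Si](C)(C)C[Mg]Cl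
Why: Nickel-catalysed Kumada-type coupling of an enol phosphate with the silylmethyl Grignard reagent replaces the phosphate with retention of alkene geometry, so CH2SiMe3 ends cis to the ester, the geometry that later places C11 equatorial.

Step 4
Reactants: 7 ethyl (2Z,6E)-7,11-dimethyl-3-[(trimethylsilyl)methyl]dodeca-2,6,10-trienoate
Product: 8 ethyl (2Z,6E,10E)-12-hydroxy-7,11-dimethyl-3-[(trimethylsilyl)methyl]dodeca-2,6,10-trienoate
Conditions: SeO2 (0.3 equiv), t-BuOOH, salicylic acid (cat.), CH2Cl2, 0 °C → rt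
Reagents that add atoms: selenium dioxide, O=[Se]=O (transfers the oxygen and is re-oxidised by tert-butyl hydroperoxide, CC(C)(C)OO)
Why: Catalytic SeO2 allylic oxidation (ene reaction then [2,3]-shift) should attack the E-methyl of the terminal isopropylidene group, the most accessible electron-rich alkene, while the ester-conjugated silylmethyl alkene is deactivated.

Step 5
Reactants: 8 ethyl (2Z,6E,10E)-12-hydroxy-7,11-dimethyl-3-[(trimethylsilyl)methyl]dodeca-2,6,10-trienoate
Product: 9 ethyl (2Z,6E,10R,11R)-10,11-epoxy-12-hydroxy-7,11-dimethyl-3-[(trimethylsilyl)methyl]dodeca-2,6-dienoate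
Conditions: Ti(OiPr)4 (10 mol%), D-(−)-diethyl tartrate (12 mol%), t-BuOOH, 4 Å MS, CH2Cl2, −20 °C
Reagents that add atoms: tert-butyl hydroperoxide, CC(C)(C)OO
Why: Sharpless asymmetric epoxidation is directed by the allylic hydroxyl, so only the 10,11-alkene reacts, and the D-(−)-tartrate ligand should deliver oxygen to the face that gives the (10R,11R)-epoxide (the antipode of the (2S,3S)-epoxy alcohols obtained with L-(+)-tartrate).

Step 6
Reactants: 9 ethyl (2Z,6E,10R,11R)-10,11-epoxy-12-hydroxy-7,11-dimethyl-3-[(trimethylsilyl)methyl]dodeca-2,6-dienoate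
Product: 10 ethyl (2Z,6E,10R,11R)-12-[(tert-butyldiphenylsilyl)oxy]-10,11-epoxy-7,11-dimethyl-3-[(trimethylsilyl)methyl]dodeca-2,6-dienoate
Conditions: TBDPSCl, imidazole, DMF, 0 °C → rt
Reagents that add atoms: tert-butyl(chloro)diphenylsilane, CC(C)(C)[Si](Cl)(c1ccccc1)c1ccccc1
Why: Standard silylation of the primary alcohol gives a bulky, weakly basic ether that should leave the Lewis acid of step 9 on the epoxide oxygen and is too hindered to trap a cation.

Step 7
Reactants: 10 ethyl (2Z,6E,10R,11R)-12-[(tert-butyldiphenylsilyl)oxy]-10,11-epoxy-7,11-dimethyl-3-[(trimethylsilyl)methyl]dodeca-2,6-dienoate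
Product: 11 (2Z,6E,10R,11R)-12-[(tert-butyldiphenylsilyl)oxy]-10,11-epoxy-7,11-dimethyl-3-[(trimethylsilyl)methyl]dodeca-2,6-dien-1-ol
Conditions: DIBAL-H (2.3 equiv), CH2Cl2, −78 °C; Rochelle salt
Reagents that add atoms: none
Why: DIBAL-H reduces the conjugated ester to the allylic alcohol by 1,2-hydride addition at −78 °C, where the trisubstituted epoxide and the silyl ether are inert.

Step 8
Reactants: 11 (2Z,6E,10R,11R)-12-[(tert-butyldiphenylsilyl)oxy]-10,11-epoxy-7,11-dimethyl-3-[(trimethylsilyl)methyl]dodeca-2,6-dien-1-ol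
Product: 12 (2Z,6E,10R,11R)-1-[(tert-butyldimethylsilyl)oxy]-12-[(tert-butyldiphenylsilyl)oxy]-10,11-epoxy-7,11-dimethyl-3-[(trimethylsilyl)methyl]dodeca-2,6-diene
Conditions: TBSCl, imidazole, DMF, 0 °C
Reagents that add atoms: tert-butyl(chloro)dimethylsilane, CC(C)(C)[Si](C)(C)Cl
Why: Silylation under basic conditions masks the allylic alcohol as an ether which, unlike an allylic ester, offers a Lewis acid no leaving group for 1,4-elimination across the neighbouring allylsilane.

Step 9
Reactants: 12 (2Z,6E,10R,11R)-1-[(tert-butyldimethylsilyl)oxy]-12-[(tert-butyldiphenylsilyl)oxy]-10,11-epoxy-7,11-dimethyl-3-[(trimethylsilyl)methyl]dodeca-2,6-diene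
Product: 13 (3R,4S,5S,9R,10R)-11-[(tert-butyldimethylsilyl)oxy]-18-[(tert-butyldiphenylsilyl)oxy]-12,13,14,15,16-pentanorlabd-8(17)-en-3-ol
Conditions: MeAlCl2 (2.5 equiv), CH2Cl2, −78 °C; then Et3N–MeOH, aq NaHCO3
Reagents that add atoms: none
Why: MeAlCl2 binds the epoxide oxygen and the C5=C10 alkene attacks C4 from the side opposite the breaking C4–O bond (6-endo closure of ring A, new bond C4–C5), the C10 cation so formed is taken by C9 of the allylsilane (6-endo closure of ring B, new bond C9–C10), and loss of the silyl group from C17 leaves the C8=C17 alkene. This is a Lewis-acid epoxy-polyene cyclisation with allylsilane termination, a known reaction type. C3 keeps the configuration set in step 5 with its oxygen equatorial in the chair, and C4 is inverted by the backside attack, so the E-placed CH2OTBDPS (C18) becomes equatorial and the methyl (C19) axial. C5 and C10 are fixed by anti addition across the E C5=C10 alkene and C9 by the geometry of the C8=C9 alkene (C7 trans to C11) in a chair–chair fold, which gives the trans ring fusion and the equatorial C11 arm. The step needs opening at the more substituted epoxide carbon, a complete second ring closure and a single alkene position: the first is favoured by the tertiary C4 and by a bulky silyl ether that neither chelates aluminium nor traps the cation, the others by the high nucleophilicity of the allylsilane and by silicon leaving faster than any proton, while the C11 silyl ether gives the Lewis acid no allylic leaving group.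

Step 10
Reactants: 13 (3R,4S,5S,9R,10R)-11-[(tert-butyldimethylsilyl)oxy]-18-[(tert-butyldiphenylsilyl)oxy]-12,13,14,15,16-pentanorlabd-8(17)-en-3-ol
Product: 14 (3R,4S,5S,9R,10R)-18-[(tert-butyldiphenylsilyl)oxy]-12,13,14,15,16-pentanorlabd-8(17)-ene-3,11-diol
Conditions: PPTS (0.2 equiv), MeOH, rt
Reagents that add atoms: none
Why: Acid-catalysed methanolysis should cleave the primary TBS ether far faster than the neopentyl TBDPS ether (graded silyl ether lability), and PPTS is too weak to move the exocyclic alkene.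

Step 11
Reactants: 14 (3R,4S,5S,9R,10R)-18-[(tert-butyldiphenylsilyl)oxy]-12,13,14,15,16-pentanorlabd-8(17)-ene-3,11-diol
Product: 15 18-[(tert-butyldiphenylsilyl)oxy]-11-(phenylsulfanyl)-12,13,14,15,16-pentanorlabd-8(17)-en-3-ol (ring configuration as in 13)
Conditions: PhSSPh, n-Bu3P, pyridine, rt
Reagents that add atoms: diphenyl disulfide, c1ccc(SSc2ccccc2)cc1
Why: In the Hata reaction the alkoxyphosphonium of the primary C11 alcohol is displaced by thiophenolate (SN2), while the hindered secondary C3 alcohol next to quaternary C4 should not react.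

Step 12
Reactants: 15 18-[(tert-butyldiphenylsilyl)oxy]-11-(phenylsulfanyl)-12,13,14,15,16-pentanorlabd-8(17)-en-3-ol
Product: 16 18-[(tert-butyldiphenylsilyl)oxy]-11-(phenylsulfonyl)-12,13,14,15,16-pentanorlabd-8(17)-en-3-ol (ring configuration as in 13)
Conditions: (NH4)6Mo7O24·4H2O (10 mol%), 30% H2O2, EtOH, 0 °C → rt
Reagents that add atoms: hydrogen peroxide, OO
Why: Molybdate-catalysed peroxide oxidation takes a sulfide to the sulfone and should not epoxidise the unactivated 1,1-disubstituted alkene.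

Step 13
Reactants: 17 1,3-dihydroxyacetone
Product: 19 4-(hydroxymethyl)furan-2(5H)-one, via hydroxy enoate 18 (not isolated)
Conditions: Ph3P=CHCO2Et, CH2Cl2, rt
Reagents that add atoms: ethyl (triphenylphosphoranylidene)acetate, CCOC(=O)C=P(c1ccccc1)(c1ccccc1)c1ccccc1
Why: Wittig olefination of the ketone gives an enoate whose β-carbon bears two identical CH2OH arms, and the arm cis to the ester lactonises, so the ring fixes the cis relation of the future C15 and C16 and leaves the trans arm (C12) free.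

Step 14
Reactants: 19 4-(hydroxymethyl)furan-2(5H)-one
Product: 20 4-(bromomethyl)furan-2(5H)-one
Conditions: CBr4, PPh3, CH2Cl2, 0 °C
Reagents that add atoms: carbon tetrabromide, BrC(Br)(Br)Br
Why: Appel bromination converts the primary alcohol into the bromide under neutral conditions that the base-sensitive butenolide tolerates.

Step 15
Reactants: 20 4-(bromomethyl)furan-2(5H)-one
Product: 21 (2E)-2-(bromomethyl)but-2-ene-1,4-diol (the two CH2OH groups cis)
Conditions: DIBAL-H (3.5 equiv), CH2Cl2, −78 → 0 °C; Rochelle salt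
Reagents that add atoms: none
Why: Excess DIBAL-H should reduce the lactone through the lactol to the cis ene-diol by 1,2-hydride additions and, as in the reduction of 4-bromocrotonates to bromo allylic alcohols, this electrophilic hydride should spare the allylic bromide at low temperature.

Step 16
Reactants: 21 (2E)-2-(bromomethyl)but-2-ene-1,4-diol
Product: 22 (2E)-2-(bromomethyl)-1,4-bis[(tert-butyldimethylsilyl)oxy]but-2-ene (the two CH2O arms cis)
Conditions: TBSOTf, 2,6-lutidine, CH2Cl2, −78 °C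
Reagents that add atoms: tert-butyldimethylsilyl trifluoromethanesulfonate, CC(C)(C)[Si](C)(C)OS(=O)(=O)C(F)(F)F
Why: Silylation with the triflate and a hindered non-nucleophilic base is complete at −78 °C, so neither chloride nor an amine is present to displace the allylic bromide.

Step 17
Reactants: 16 18-[(tert-butyldiphenylsilyl)oxy]-11-(phenylsulfonyl)-12,13,14,15,16-pentanorlabd-8(17)-en-3-ol; 22 (2E)-2-(bromomethyl)-1,4-bis[(tert-butyldimethylsilyl)oxy]but-2-ene
Product: 24 (13Z)-15,16-bis[(tert-butyldimethylsilyl)oxy]-18-[(tert-butyldiphenylsilyl)oxy]-11-(phenylsulfonyl)labda-8(17),13-dien-3-ol (both C11 epimers), via dilithiated sulfone 23 (not isolated)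
Conditions: n-BuLi (2.2 equiv), THF–HMPA, −78 °C; then 22, −78 → −40 °C; H2O quench
Reagents that add atoms: none
Why: The α-sulfonyl carbanion, generated beside the lithium alkoxide of the hindered C3 hydroxyl, displaces the primary allylic bromide by SN2 (Julia-type sulfone alkylation), forming C11–C12 without touching the alkene geometry, and the new C11 centre disappears in step 18.

Step 18
Reactants: 24 (13Z)-15,16-bis[(tert-butyldimethylsilyl)oxy]-18-[(tert-butyldiphenylsilyl)oxy]-11-(phenylsulfonyl)labda-8(17),13-dien-3-ol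
Product: 25 (13Z)-15,16-bis[(tert-butyldimethylsilyl)oxy]-18-[(tert-butyldiphenylsilyl)oxy]labda-8(17),13-dien-3-ol (ring configuration as in 13)
Conditions: 6% Na(Hg), Na2HPO4, MeOH–THF, −20 °C
Reagents that add atoms: none
Why: Reductive desulfonylation by electron transfer cleaves the C–S bond and protonates C11; no leaving group is β to C11, so no elimination can follow, and allylic silyl ethers should survive buffered sodium amalgam.

Step 19
Reactants: 25 (13Z)-15,16-bis[(tert-butyldimethylsilyl)oxy]-18-[(tert-butyldiphenylsilyl)oxy]labda-8(17),13-dien-3-ol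
Product: 26 (13Z)-15,16-bis[(tert-butyldimethylsilyl)oxy]-18-[(tert-butyldiphenylsilyl)oxy]labda-8(17),13-dien-3-one
Conditions: Dess–Martin periodinane, NaHCO3, CH2Cl2, 0 °C → rt
Reagents that add atoms: none
Why: Dess–Martin oxidation converts the hindered secondary alcohol into the ketone under near-neutral conditions that leave silyl ethers and both alkenes alone.

Step 20
Reactants: 26 (13Z)-15,16-bis[(tert-butyldimethylsilyl)oxy]-18-[(tert-butyldiphenylsilyl)oxy]labda-8(17),13-dien-3-one
Product: 28 (13Z)-15,16-bis[(tert-butyldimethylsilyl)oxy]-18-[(tert-butyldiphenylsilyl)oxy]-2-hydroxylabda-8(17),13-dien-3-one (C2 hydroxyl equatorial and trans to C20), via potassium enolate 27 (not isolated)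
Conditions: KHMDS, THF, −78 °C; then 3-phenyl-2-(phenylsulfonyl)oxaziridine, −78 °C; AcOH quench
Reagents that add atoms: 3-phenyl-2-(phenylsulfonyl)oxaziridine, O=S(=O)(c1ccccc1)N1OC1c1ccccc1
Why: C4 is quaternary, so only the C2 enolate can form, and Davis oxidation should deliver oxygen to the face opposite the axial C20 and C19 methyl groups, giving the equatorial C2 hydroxyl, which is also the more stable epimer of this enolisable centre.

Step 21
Reactants: 28 (13Z)-15,16-bis[(tert-butyldimethylsilyl)oxy]-18-[(tert-butyldiphenylsilyl)oxy]-2-hydroxylabda-8(17),13-dien-3-one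
Product: 29 (13Z)-2,15,16-tris[(tert-butyldimethylsilyl)oxy]-18-[(tert-butyldiphenylsilyl)oxy]labda-8(17),13-dien-3-one
Conditions: TBSOTf, 2,6-lutidine, CH2Cl2, −78 → 0 °C
Reagents that add atoms: tert-butyldimethylsilyl trifluoromethanesulfonate, CC(C)(C)[Si](C)(C)OS(=O)(=O)C(F)(F)F
Why: Silylation of the unhindered equatorial C2 hydroxyl blocks that oxygen, so that only O3 can be acylated later, and stops ketol isomerisation.

Step 22
Reactants: 29 (13Z)-2,15,16-tris[(tert-butyldimethylsilyl)oxy]-18-[(tert-butyldiphenylsilyl)oxy]labda-8(17),13-dien-3-one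
Product: 30 (13Z)-2,15,16-tris[(tert-butyldimethylsilyl)oxy]-18-[(tert-butyldiphenylsilyl)oxy]labda-8(17),13-dien-3-ol (C3 hydroxyl equatorial and trans to the C2 oxygen)
Conditions: NaBH4, MeOH–THF, −20 → 0 °C
Reagents that add atoms: none
Why: Hydride should add to the C3 ketone along the axial trajectory on the face away from the axial C4 methyl, the usual course for 4,4-disubstituted 3-oxo trans-decalins, giving the equatorial alcohol.

Step 23
Reactants: 30 (13Z)-2,15,16-tris[(tert-butyldimethylsilyl)oxy]-18-[(tert-butyldiphenylsilyl)oxy]labda-8(17),13-dien-3-ol; 31 angelic acid [(2Z)-2-methylbut-2-enoic acid]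
Product: 33 (13Z)-2,15,16-tris[(tert-butyldimethylsilyl)oxy]-18-[(tert-butyldiphenylsilyl)oxy]labda-8(17),13-dien-3-yl (2Z)-2-methylbut-2-enoate, via mixed anhydride 32 (not isolated)
Conditions: 31, 2,4,6-trichlorobenzoyl chloride, Et3N, toluene, rt; then 30, toluene, 80 °C
Reagents that add atoms: none
Why: Yamaguchi-type esterification through the mixed anhydride, run without a nucleophilic catalyst such as DMAP, is the established way to acylate hindered alcohols with angelic acid without the addition–elimination that isomerises the Z-alkene to the tiglate.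

Step 24
Reactants: 33 (13Z)-2,15,16-tris[(tert-butyldimethylsilyl)oxy]-18-[(tert-butyldiphenylsilyl)oxy]labda-8(17),13-dien-3-yl (2Z)-2-methylbut-2-enoate
Product: 34 CNP0324138.1, (2S,3S,4S,5S,9R,10S,13Z)-2,15,16,18-tetrahydroxylabda-8(17),13-dien-3-yl (2Z)-2-methylbut-2-enoate
Conditions: HF·pyridine, pyridine, THF, 0 °C → rt
Reagents that add atoms: none
Why: Fluoride cleaves the three TBS ethers and the TBDPS ether in one operation under mildly acidic conditions, in which the hindered angelate should neither migrate to the freed C2 or C18 hydroxyls nor isomerise.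

**Compound list**
1 | ethyl acetoacetate | CCOC(=O)CC(C)=O | starting material
2 | geranyl bromide, (2E)-1-bromo-3,7-dimethylocta-2,6-diene | CC(C)=CCC/C(C)=C/CBr | starting material
3 | sodium lithium dianion of ethyl acetoacetate | [Na+].[Li+].[CH2-]C(=O)[CH-]C(=O)OCC | intermediate (not isolated)
4 | ethyl (6E)-7,11-dimethyl-3-oxododeca-6,10-dienoate | CCOC(=O)CC(=O)CC/C=C(C)/CCC=C(C)C | intermediate
5 | sodium (Z)-enolate of 4 | [Na+].CCOC(=O)/C=C(\[O-])CC/C=C(C)/CCC=C(C)C | intermediate (not isolated)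
6 | ethyl (2Z,6E)-3-[(diethoxyphosphoryl)oxy]-7,11-dimethyldodeca-2,6,10-trienoate | CCOC(=O)/C=C(\OP(=O)(OCC)OCC)CC/C=C(C)/CCC=C(C)C | intermediate
7 | ethyl (2Z,6E)-7,11-dimethyl-3-[(trimethylsilyl)methyl]dodeca-2,6,10-trienoate | CCOC(=O)/C=C(\C[Si](C)(C)C)CC/C=C(C)/CCC=C(C)C | intermediate
8 | ethyl (2Z,6E,10E)-12-hydroxy-7,11-dimethyl-3-[(trimethylsilyl)methyl]dodeca-2,6,10-trienoate | CCOC(=O)/C=C(\C[Si](C)(C)C)CC/C=C(C)/CC/C=C(\C)CO | intermediate
9 | ethyl (2Z,6E,10R,11R)-10,11-epoxy-12-hydroxy-7,11-dimethyl-3-[(trimethylsilyl)methyl]dodeca-2,6-dienoate | CCOC(=O)/C=C(\C[Si](C)(C)C)CC/C=C(C)/CC[C@H]1O[C@]1(C)CO | intermediate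
10 | ethyl (2Z,6E,10R,11R)-12-[(tert-butyldiphenylsilyl)oxy]-10,11-epoxy-7,11-dimethyl-3-[(trimethylsilyl)methyl]dodeca-2,6-dienoate | CCOC(=O)/C=C(\C[Si](C)(C)C)CC/C=C(C)/CC[C@H]1O[C@]1(C)CO[Si](c1ccccc1)(c1ccccc1)C(C)(C)C | intermediate
11 | (2Z,6E,10R,11R)-12-[(tert-butyldiphenylsilyl)oxy]-10,11-epoxy-7,11-dimethyl-3-[(trimethylsilyl)methyl]dodeca-2,6-dien-1-ol | OC/C=C(\C[Si](C)(C)C)CC/C=C(C)/CC[C@H]1O[C@]1(C)CO[Si](c1ccccc1)(c1ccccc1)C(C)(C)C | intermediate
12 | (2Z,6E,10R,11R)-1-[(tert-butyldimethylsilyl)oxy]-12-[(tert-butyldiphenylsilyl)oxy]-10,11-epoxy-7,11-dimethyl-3-[(trimethylsilyl)methyl]dodeca-2,6-diene (cyclisation precursor) | CC(C)(C)[Si](C)(C)OC/C=C(\C[Si](C)(C)C)CC/C=C(C)/CC[C@H]1O[C@]1(C)CO[Si](c1ccccc1)(c1ccccc1)C(C)(C)C | intermediate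
13 | (3R,4S,5S,9R,10R)-11-[(tert-butyldimethylsilyl)oxy]-18-[(tert-butyldiphenylsilyl)oxy]-12,13,14,15,16-pentanorlabd-8(17)-en-3-ol (cyclisation product; trans-decalin, O3 and C18 equatorial) | C=C1CC[C@H]2[C@@](C)(CC[C@@H](O)[C@]2(C)CO[Si](c3ccccc3)(c3ccccc3)C(C)(C)C)[C@@H]1CO[Si](C)(C)C(C)(C)C | intermediate
14 | (3R,4S,5S,9R,10R)-18-[(tert-butyldiphenylsilyl)oxy]-12,13,14,15,16-pentanorlabd-8(17)-ene-3,11-diol | C=C1CC[C@H]2[C@@](C)(CC[C@@H](O)[C@]2(C)CO[Si](c3ccccc3)(c3ccccc3)C(C)(C)C)[C@@H]1CO | intermediate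
15 | 18-[(tert-butyldiphenylsilyl)oxy]-11-(phenylsulfanyl)-12,13,14,15,16-pentanorlabd-8(17)-en-3-ol (ring configuration as in 13) | C=C1CC[C@H]2[C@@](C)(CC[C@@H](O)[C@]2(C)CO[Si](c3ccccc3)(c3ccccc3)C(C)(C)C)[C@@H]1CSc1ccccc1 | intermediate
16 | 18-[(tert-butyldiphenylsilyl)oxy]-11-(phenylsulfonyl)-12,13,14,15,16-pentanorlabd-8(17)-en-3-ol (ring configuration as in 13) | C=C1CC[C@H]2[C@@](C)(CC[C@@H](O)[C@]2(C)CO[Si](c3ccccc3)(c3ccccc3)C(C)(C)C)[C@@H]1CS(=O)(=O)c1ccccc1 | intermediate
17 | 1,3-dihydroxyacetone | OCC(=O)CO | starting material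
18 | ethyl 4-hydroxy-3-(hydroxymethyl)but-2-enoate | CCOC(=O)C=C(CO)CO | intermediate (not isolated)
19 | 4-(hydroxymethyl)furan-2(5H)-one | OCC1=CC(=O)OC1 | intermediate
20 | 4-(bromomethyl)furan-2(5H)-one | BrCC1=CC(=O)OC1 | intermediate
21 | (2E)-2-(bromomethyl)but-2-ene-1,4-diol (CH2OH groups cis) | BrC/C(CO)=C/CO | intermediate
22 | (2E)-2-(bromomethyl)-1,4-bis[(tert-butyldimethylsilyl)oxy]but-2-ene (CH2O arms cis) | BrC/C(CO[Si](C)(C)C(C)(C)C)=C/CO[Si](C)(C)C(C)(C)C | intermediate
23 | dilithio derivative of 16 (C3 alkoxide, C11 carbanion) | [Li+].[Li+].C=C1CC[C@H]2[C@@](C)(CC[C@@H]([O-])[C@]2(C)CO[Si](c3ccccc3)(c3ccccc3)C(C)(C)C)[C@@H]1[CH-]S(=O)(=O)c1ccccc1 | intermediate (not isolated)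
24 | (13Z)-15,16-bis[(tert-butyldimethylsilyl)oxy]-18-[(tert-butyldiphenylsilyl)oxy]-11-(phenylsulfonyl)labda-8(17),13-dien-3-ol (both C11 epimers; ring configuration as in 13) | C=C1CC[C@H]2[C@@](C)(CC[C@@H](O)[C@]2(C)CO[Si](c3ccccc3)(c3ccccc3)C(C)(C)C)[C@@H]1C(C/C(=C/CO[Si](C)(C)C(C)(C)C)CO[Si](C)(C)C(C)(C)C)S(=O)(=O)c1ccccc1 | intermediate
25 | (13Z)-15,16-bis[(tert-butyldimethylsilyl)oxy]-18-[(tert-butyldiphenylsilyl)oxy]labda-8(17),13-dien-3-ol (ring configuration as in 13) | C=C1CC[C@H]2[C@@](C)(CC[C@@H](O)[C@]2(C)CO[Si](c3ccccc3)(c3ccccc3)C(C)(C)C)[C@@H]1CC/C(=C/CO[Si](C)(C)C(C)(C)C)CO[Si](C)(C)C(C)(C)C | intermediate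
26 | (13Z)-15,16-bis[(tert-butyldimethylsilyl)oxy]-18-[(tert-butyldiphenylsilyl)oxy]labda-8(17),13-dien-3-one | C=C1CC[C@H]2[C@@](C)(CCC(=O)[C@]2(C)CO[Si](c3ccccc3)(c3ccccc3)C(C)(C)C)[C@@H]1CC/C(=C/CO[Si](C)(C)C(C)(C)C)CO[Si](C)(C)C(C)(C)C | intermediate
27 | potassium C2–C3 enolate of 26 | [K+].C=C1CC[C@H]2[C@@](C)(CC=C([O-])[C@]2(C)CO[Si](c3ccccc3)(c3ccccc3)C(C)(C)C)[C@@H]1CC/C(=C/CO[Si](C)(C)C(C)(C)C)CO[Si](C)(C)C(C)(C)C | intermediate (not isolated)
28 | (13Z)-15,16-bis[(tert-butyldimethylsilyl)oxy]-18-[(tert-butyldiphenylsilyl)oxy]-2-hydroxylabda-8(17),13-dien-3-one (C2–OH equatorial) | C=C1CC[C@H]2[C@@](C)(C[C@H](O)C(=O)[C@]2(C)CO[Si](c3ccccc3)(c3ccccc3)C(C)(C)C)[C@@H]1CC/C(=C/CO[Si](C)(C)C(C)(C)C)CO[Si](C)(C)C(C)(C)C | intermediate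
29 | (13Z)-2,15,16-tris[(tert-butyldimethylsilyl)oxy]-18-[(tert-butyldiphenylsilyl)oxy]labda-8(17),13-dien-3-one | C=C1CC[C@H]2[C@@](C)(C[C@H](O[Si](C)(C)C(C)(C)C)C(=O)[C@]2(C)CO[Si](c3ccccc3)(c3ccccc3)C(C)(C)C)[C@@H]1CC/C(=C/CO[Si](C)(C)C(C)(C)C)CO[Si](C)(C)C(C)(C)C | intermediate
30 | (13Z)-2,15,16-tris[(tert-butyldimethylsilyl)oxy]-18-[(tert-butyldiphenylsilyl)oxy]labda-8(17),13-dien-3-ol (C3–OH equatorial, trans to O2) | C=C1CC[C@H]2[C@@](C)(C[C@H](O[Si](C)(C)C(C)(C)C)[C@@H](O)[C@]2(C)CO[Si](c3ccccc3)(c3ccccc3)C(C)(C)C)[C@@H]1CC/C(=C/CO[Si](C)(C)C(C)(C)C)CO[Si](C)(C)C(C)(C)C | intermediate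
31 | angelic acid, (2Z)-2-methylbut-2-enoic acid | C/C=C(/C)C(=O)O | starting material
32 | (2Z)-2-methylbut-2-enoic 2,4,6-trichlorobenzoic anhydride | C/C=C(/C)C(=O)OC(=O)c1c(Cl)cc(Cl)cc1Cl | intermediate (not isolated)
33 | (13Z)-2,15,16-tris[(tert-butyldimethylsilyl)oxy]-18-[(tert-butyldiphenylsilyl)oxy]labda-8(17),13-dien-3-yl (2Z)-2-methylbut-2-enoate | C=C1CC[C@H]2[C@@](C)(C[C@H](O[Si](C)(C)C(C)(C)C)[C@@H](OC(=O)/C(C)=C\C)[C@]2(C)CO[Si](c3ccccc3)(c3ccccc3)C(C)(C)C)[C@@H]1CC/C(=C/CO[Si](C)(C)C(C)(C)C)CO[Si](C)(C)C(C)(C)C | intermediate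
34 | CNP0324138.1, (2S,3S,4S,5S,9R,10S,13Z)-2,15,16,18-tetrahydroxylabda-8(17),13-dien-3-yl (2Z)-2-methylbut-2-enoate | C=C1CC[C@H]2[C@@](C)(C[C@H](O)[C@@H](OC(=O)/C(C)=C\C)[C@]2(C)CO)[C@@H]1CC/C(=C/CO)CO | target

**Step count**
Total: 24 steps. Longest linear sequence: 20 steps (steps 1–12 and 17–24, from 1 and 2 to 34); the side-chain bromide 22 takes 4 steps (13–16) and enters at step 17.

**Steps most likely to fail**

Step 9. The tertiary epoxide carbon carries an inductively withdrawing CH2OSi group, so ionisation may be slow; hydride shift to a C3 ketone, monocyclisation or attack at the secondary epoxide carbon could then outrun the double ring closure. The fallback replaces the cationic opening by a radical one.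
- From enol phosphate 6, Me2CuLi (Et2O, −78 °C) would give ethyl (2E,6E)-3,7,11-trimethyldodeca-2,6,10-trienoate F1.
- The operations of steps 4 to 8 would then give, in turn: the 12-hydroxy ester F2, the (10R,11R)-epoxy alcohol F3, its TBDPS ether F4, the allylic alcohol F5 and the 1-O-TBS ether F6.
- Treating F6 with Cp2TiCl (from Cp2TiCl2 and Mn, THF, rt) opens the epoxide homolytically to a C4 radical that does not feel the β-oxygen. The 6-endo/6-endo radical cascade ends by titanium-mediated β-hydride loss towards the exocyclic alkene and comes back to the route at 13.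
- In this variant C4 would be set by the preference of the bulky silyloxymethyl group for the equatorial site in the chair transition state, not by inversion. Endocyclic alkene isomers would have to be separated.

Step 23. Acylation of the C3 hydroxyl, flanked by quaternary C4 and the C2 silyl ether, may be slow; prolonged heating invites Z to E isomerisation of the angeloyl unit. The fallback builds the Z-alkene on the ester after acylation.
- From 30, esterification with 2-[bis(2,2,2-trifluoroethoxy)phosphoryl]propanoic acid (DIC, DMAP, CH2Cl2) would give the C3 2-[bis(2,2,2-trifluoroethoxy)phosphoryl]propanoate F7. This acid cannot isomerise, so forcing conditions are allowed.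
- Still–Gennari olefination of F7 with acetaldehyde (KHMDS, 18-crown-6, THF, −78 °C) forms the Z-trisubstituted alkene and comes back to the route at 33.

Step 15. Reduction may stop at the lactol, which dehydrates to a furan on work-up, or hydride may remove the allylic bromide on warming. The fallback reduces the lactone before any halide is present.
- From 19, 4-methoxybenzyl trichloroacetimidate (cat. CSA, CH2Cl2) would give 4-{[(4-methoxybenzyl)oxy]methyl}furan-2(5H)-one F8.
- DIBAL-H reduces the lactone to (2E)-2-{[(4-methoxybenzyl)oxy]methyl}but-2-ene-1,4-diol F9.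
- TBSCl and imidazole give the bis-TBS ether F10.
- DDQ (CH2Cl2, pH 7 buffer) removes the PMB group to give (2Z)-4-[(tert-butyldimethylsilyl)oxy]-2-{[(tert-butyldimethylsilyl)oxy]methyl}but-2-en-1-ol F11.
- Appel bromination (CBr4, PPh3) of F11 comes back to the route at 22.

**Further compounds**
F1 | step 9 | ethyl (2E,6E)-3,7,11-trimethyldodeca-2,6,10-trienoate | CCOC(=O)/C=C(\C)CC/C=C(C)/CCC=C(C)C
F2 | step 9 | ethyl (2E,6E,10E)-12-hydroxy-3,7,11-trimethyldodeca-2,6,10-trienoate | CCOC(=O)/C=C(\C)CC/C=C(C)/CC/C=C(\C)CO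
F3 | step 9 | ethyl (2E,6E,10R,11R)-10,11-epoxy-12-hydroxy-3,7,11-trimethyldodeca-2,6-dienoate | CCOC(=O)/C=C(\C)CC/C=C(C)/CC[C@H]1O[C@]1(C)CO
F4 | step 9 | ethyl (2E,6E,10R,11R)-12-[(tert-butyldiphenylsilyl)oxy]-10,11-epoxy-3,7,11-trimethyldodeca-2,6-dienoate | CCOC(=O)/C=C(\C)CC/C=C(C)/CC[C@H]1O[C@]1(C)CO[Si](c1ccccc1)(c1ccccc1)C(C)(C)C
F5 | step 9 | (2E,6E,10R,11R)-12-[(tert-butyldiphenylsilyl)oxy]-10,11-epoxy-3,7,11-trimethyldodeca-2,6-dien-1-ol | OC/C=C(\C)CC/C=C(C)/CC[C@H]1O[C@]1(C)CO[Si](c1ccccc1)(c1ccccc1)C(C)(C)C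
F6 | step 9 | (2E,6E,10R,11R)-1-[(tert-butyldimethylsilyl)oxy]-12-[(tert-butyldiphenylsilyl)oxy]-10,11-epoxy-3,7,11-trimethyldodeca-2,6-diene | CC(C)(C)[Si](C)(C)OC/C=C(\C)CC/C=C(C)/CC[C@H]1O[C@]1(C)CO[Si](c1ccccc1)(c1ccccc1)C(C)(C)C
F7 | step 23 | (13Z)-2,15,16-tris[(tert-butyldimethylsilyl)oxy]-18-[(tert-butyldiphenylsilyl)oxy]labda-8(17),13-dien-3-yl 2-[bis(2,2,2-trifluoroethoxy)phosphoryl]propanoate | C=C1CC[C@H]2[C@@](C)(C[C@H](O[Si](C)(C)C(C)(C)C)[C@@H](OC(=O)C(C)P(=O)(OCC(F)(F)F)OCC(F)(F)F)[C@]2(C)CO[Si](c3ccccc3)(c3ccccc3)C(C)(C)C)[C@@H]1CC/C(=C/CO[Si](C)(C)C(C)(C)C)CO[Si](C)(C)C(C)(C)C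
F8 | step 15 | 4-{[(4-methoxybenzyl)oxy]methyl}furan-2(5H)-one | COc1ccc(COCC2=CC(=O)OC2)cc1
F9 | step 15 | (2E)-2-{[(4-methoxybenzyl)oxy]methyl}but-2-ene-1,4-diol | COc1ccc(COC/C(CO)=C/CO)cc1
F10 | step 15 | (2Z)-1,4-bis[(tert-butyldimethylsilyl)oxy]-2-{[(4-methoxybenzyl)oxy]methyl}but-2-ene | COc1ccc(COC/C(CO[Si](C)(C)C(C)(C)C)=C/CO[Si](C)(C)C(C)(C)C)cc1
F11 | step 15 | (2Z)-4-[(tert-butyldimethylsilyl)oxy]-2-{[(tert-butyldimethylsilyl)oxy]methyl}but-2-en-1-ol | OC/C(CO[Si](C)(C)C(C)(C)C)=C/CO[Si](C)(C)C(C)(C)C
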